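I start with the feed, the easy step: it brings the charge in evenly over 80 min, so 12.5% is in at 10.0 min and 31.2% at 25.0 min.

| setting | gamma | flask |
|---|---|---|
| free monomer | 0.010 M (fed, over 80 min) | 0.010 M (fed, over 80 min) |
| protic impurity | 0.30 mM | 0.200 mM |
| initiator | 0.50 mM | 0.50 mM |
| remark | run made earlier |  |
| time |  | 80 min |

- average number of monomer units in a chain (chains begun, living or dead) at 80 min
- part of the free monomer that has reacted at 80 min

- gamma (time / min: monomer in chains / %, free monomer / %): 1.33: 0.1, 1.9; 4.00: 0, 3.6; 6.00: 0.7, 4.9; 10.0: 0, 8.6; 15.0: 0.9, 14.2; 20.0: 1.7, 20.0; 25.0: 1.2, 25.5

(standard deviation of a reading: 0.5 percentage points)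

- the average divides the monomer in chains by the number of chains begun, living and dead together
- the earlier runs were read with a standard deviation of 0.5 percentage points
- the earlier runs do not show the number of chains; that part of a forecast is a guess
- percentages count the whole charge, also what has not yet gone in
- no earlier run changes the charge of protic impurity; that part of a forecast is a guess

I read the free monomer column of the gamma table against that feed. At 10.0 min the gamma run falls short of the feed by 3.9 percentage points, and over the next 15.0 min the shortfall grows by 1.8 points. Free monomer averages 17.0% of the charge across those rows, so I read 138 min for the lifetime of free monomer, the amount held divided by its rate of loss, the inverse of a pseudo-first-order rate constant. Each reading carries 0.5 points, so this lifetime is rough.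

The 80 min of this flask then count 0.580 lifetimes. If the lifetime holds, my reckoning for a steady feed leaves 75.9% of the charge free at the end, so the thing to watch is whether the shortfall keeps its slow pace.

The forecast sees “followed by slow first-order consumption” and gives c as 25% (range 17% to 34%) and dp as 4.5 (range 3 to 8).

The flask gives c of 56.0% and dp of 9.82.

    free monomer + initiator → living end + monomer in chains (k = 0.160 /M/s)
    free monomer + living end → monomer in chains + living end, rate k2*[living end]*[free monomer] (k = 0.880 /M/s)
    free monomer → uncatalysed product (k = 6.50 × 10⁻⁵ /s)
    protic impurity + free monomer → quenched substrate (k = 29.0 /M/s)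

In this flask at 80.0 min the living end stands at 4.53 × 10⁻⁴ M, so growth on it takes free monomer at 0.0239 /min, faster than the uncatalysed step at 0.00390 /min, and those two steps together give a lifetime of 36.0 min, against the 138 min read from the gamma run between 10.0 min and 25.0 min. The neighbour flask with 3.0 × 10⁻⁴ M of initiator holds 2.79 × 10⁻⁴ M of living end at that time, so the same sum gives it 53.6 min, shorter than the gamma reading by a factor of 2.57, and that neighbour flask ends with 56% of its free monomer left.

The numbers in the tables stem from a simulated flask for an exercise, noise included.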